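The leftover was what I reckoned from: after 10.0 d Tuesday's flask still held 18.4% of its Ek, and Friday's, with more Ez, held less, 6.7%. The new flasks, elm, larch and birch, differ from these runs by a little Ez and are read at that same time.

| flask | Ek | Ji | Ez | Xi | remark | time |
|---|---|---|---|---|---|---|
| Tuesday's | 0.40 M | 0.80 M | 0.13 M | 0.040 M | run made earlier |  |
| Saturday's | 0.40 M | 0.80 M | 0.23 M | 0.040 M | run made earlier |  |
| Friday's | 0.40 M | 0.80 M | 0.45 M | 0.040 M | run made earlier |  |
| elm | 0.40 M | 0.800 M | 0.120 M | 0.0400 M |  | 10 d |
| birch | 0.40 M | 0.800 M | 0.480 M | 0.0400 M |  | 10 d |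
| larch | 0.40 M | 0.800 M | 0.240 M | 0.0400 M |  | 10 d |

| run | time / d | Ek / % | JiJy / % |
|---|---|---|---|
| Tuesday's | 2.50 | 64.3 | 34.4 |
| Tuesday's | 5.00 | 44.6 | 54.1 |
| Tuesday's | 8.00 | 26.9 | 70.5 |
| Tuesday's | 10.0 | 18.4 | 80.5 |
| Saturday's | 1.25 | 76.1 | 21.7 |
| Saturday's | 4.00 | 48.9 | 50.9 |
| Saturday's | 6.00 | 33.6 | 64.4 |
| Saturday's | 10.0 | 15.2 | 84.6 |
| Friday's | 0.833 | 79.4 | 18.7 |
| Friday's | 1.67 | 67.6 | 31.0 |
| Friday's | 4.00 | 40.9 | 56.6 |
| Friday's | 10.0 | 6.7 | 92.0 |

(standard deviation of a reading: 0.5 percentage points)

- the analysis behind the earlier runs scatters by 0.5 percentage points, standard deviation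

1. part of the Ek that has reacted at the end, elm
2. part of the Ek that has reacted at the end, birch
3. part of the Ek that has reacted at the end, larch
4. what raising the concentration of Ez from its lowest to its highest value here does to the part of the Ek that has reacted (changes below 5 percentage points count as none) (no change / it rises / it falls)

The readings stood on a ladder of times. On the first rung is the part of the charge read neither as Ek nor as JiJy: in Friday's run the gap in the balance was 1.9 percentage points at 0.833 d and 1.3 points at 10.0 d, so it had opened before the first reading and stayed small. Next comes the time constant of Ek, taken as pseudo-first-order: I defined N as the logarithm of charged over left, the number of time constants gone through. That gave N = 1.69 on Tuesday, or 5.92 d each, and 2.70 on Friday, or 3.70 d each. Last comes the drift of that rate: in Friday's run it went from 0.192 /d early to 0.302 /d late. N at the end sums that drift, so I needed no rate law.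

I took the nearest earlier run as the zero of the scale and reckoned the departure from it. From Tuesday to Friday N rose at 3.16 /M; this is the gain S, the extra time constants of Ek per molar of Ez added at fixed other charges and time. Saturday's N, 1.88, lies under that line's 2.01, so S is an average. But doubling it moves birch by 0.55 points, against a scatter of 0.5 points. So I reckoned 81.0% for elm, 85.3% for larch and 93.9% for birch, a rise of 13 points.

The forecast, on the grounds that “All three new runs use the same charges and the same 10 days”, drew a quadratic instead and gave slightly different values: 81.4% for elm, 85.2% for larch, 94.2% for birch, and it rises.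

The flask gave 81.4% for elm, 86.5% for larch and 93.8% for birch: it rises, by 12 points.

    Ek ⇌ Jy + Ly (K = 2.80 × 10⁻⁴ M, k = 1.40 × 10⁻⁴ /s)
    Ji + Jy → JiJy (k = 1.40 × 10⁻⁴ /M/s)
    Ji + Ly ⇌ JiLy, settled at all times (K = 2.20 /M)
    Ez + Ly → EzLy (k = 1.10 × 10⁻⁴ /M/s)
    Ly → Eb (k = 2.20 × 10⁻⁵ /s)
    Jy + Xi → JyXi (k = 2.40 × 10⁻⁵ /M/s)

At 10.0 d birch held 0.235 M of EzLy, more than elm's 0.0817 M. Between these two flasks N rose at 3.05 /M, beside S at 3.16 /M. Starting from birch, S put a neighbour flask charged with 0.60 M of Ez at 4.25% of its Ek left, and that flask still held 3.8%.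

All runs were computed for an exercise; noise was put on by code.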